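Remark on the chemistry: coumarin atoms are numbered O1 to C8a (ring A is the benzenoid ring, ring B the pyranone ring). The acyl side chain is numbered C1' to C8' (ring C is C1' to C6', C7' is the carbinol carbon, C8' its methyl group). Intermediate 16 is drawn with an ethyl group on zinc; the zinc may instead carry methanesulfonate, which does not alter the stereochemical course.

## Analysis of the target

Target 35 is a hexasubstituted coumarin. Ring A carries OMe at C5, a prenyl group at C6, a free OH at C7 and an acyl group at C8; ring B carries methyl groups at C3 and C4. The acyl group is a cyclohex-1-ene-1-carbonyl unit (ring C) whose only alkene, C1'=C2', is conjugated with the ketone. Ring C bears a methyl group at C5' (R) and a 1-hydroxyethyl group at C6' (R), with the carbinol carbon C7' (S) outside the ring. The three stereocentres are contiguous: the C5' methyl and the C6' side chain are cis on ring C, and along the chain C1'–C6'–C7'–C8' the C5' branch and the hydroxyl group are anti. Sensitive sites are the coumarin lactone (nucleophiles, strong base), the prenyl group beside a phenol (acid closes a chroman), the o-hydroxyaryl enone (the phenoxide can add to C2') and the electron-rich alkenes. The difficulty is to join a dense, partly exocyclic stereotriad through a ketone to C8, the most crowded position of ring A, on an arene that cannot safely be turned into a carbanion because of its lactone, while three different alkenes coexist. The strategy rests on C1'=C2': it is the only alkene of ring C, it is trisubstituted, and it touches none of C5', C6' and C7'. Ring C can therefore be closed last at that bond, from an open chain in which the triad has been set by acyclic stereocontrol and C1' is an exo-methylene carbon on the aryl ketone.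

## Retrosynthetic reasoning

The O–Si bonds at O7 and at the C7' oxygen are cut first, so 35 comes from bis-silyl ether 34. The phenol must be masked through the late steps because its anion would add to an enone, and the secondary alcohol must be masked because an oxidation precedes ring closure. One fluoride treatment has to remove both groups without touching lactone, prenyl group or enone.

In 34 the C1'=C2' bond of ring C is cut, which gives the open 1,7-dienone 33. This bond is chosen because it is the only ring bond that is not attached to a stereocentre on both sides and whose formation creates no stereocentre. The forward ring-closing metathesis has to pick the vinyl group and the exo-methylene group out of four alkenes and close a six-membered ring on a crowded, electron-poor 1,1-disubstituted alkene.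

In 33 the bond between the ketone carbon and C1' is cut after a change of oxidation level: 33 comes from allylic alcohol 32, and 32 from aldehyde 30 and 2-iodoalkene 20. Cutting here makes the arene the electrophile, so no aryl anion is needed beside the lactone, and it brings in C1' with its exo-methylene carbon already attached. The forward coupling must add an alkenyl group to an aldehyde flanked by two ortho substituents and leave the lactone alone.

Iodoalkene 20 is traced to silyl ether 18 and alcohol 17 by removing H–I from C1' and its methylene carbon. A terminal alkyne is thus the latent form of the C1' unit, and the forward step needs Markovnikov addition to the alkyne in the presence of a terminal alkene and a silyl ether.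

In 17 the C6'–C7' bond is cut to give propargylic mesylate 14 and acetaldehyde 15. This single disconnection accounts for both C6' and C7': the configuration of the mesylate carbon is relayed to C6', and the cyclic transition state of the allenylmetal addition gives the anti relationship to C7'. The alkyne needed for 20 is part of the nucleophile.

Mesylate 14 goes back through alcohols 13 and 12 to ynone 11, where the C–O stereocentre is removed. A catalyst-controlled ketone reduction can then set this centre independently of the neighbouring C5'.

Ynone 11 is cut between the carbonyl carbon and the alkyne, to Weinreb amide 10 and hence acid 8. The C5'–CH3 bond of 8 is cut back to imide 6, imide 4, hex-5-enoic acid 1 and auxiliary 2. The butenyl chain of 1 already contains C2' to C4' and the vinyl group for the metathesis, so only the methyl group has to be added under auxiliary control.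

Aldehyde 30 is simplified by removing the silyl group (29), then the two terminal methyl groups of the prenyl unit (allyl compound 28), then by returning the allyl group from C6 to O7 (ether 27). Delivering the carbon from O7 by sigmatropic shift avoids the O- versus C-alkylation problem and can only end at C6, because C8 is occupied.

Ether 27 is cut at its O-allyl bond (26), at its O-methyl bond (25) and at the C8–CHO bond (23). Coumarin 23 is cut across ring B into phloroglucinol 21 and keto ester 22. The symmetry of 21 makes the ring-B annulation regiochemically unambiguous; the forward formylation must then choose C8 over C6, and the methylation must choose O5 over the hydrogen-bonded O7.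

## Alternatives that were turned down

Alternative 1: Ring C is cut at C5'–C6' by a retro-electrocyclisation. This leads to butenolide A1, which carries a (1Z,3E)-pentadienyl arm on the lactone α-carbon and holds C7' as its only stereocentre. In the forward direction, heating A1 would close the hexatriene (butenolide alkene plus dienyl arm) by disrotation to the bicyclic dienyl lactone A2. For it: one pericyclic step makes ring C and both C5' and C6' from a single purchased stereocentre, disrotation of the two outside groups gives the required cis relationship, and the lactone carbonyl is the future ketone carbon. On ring formation and stereocentre economy it is stronger than the chosen route. Against it: the facial bias comes from one methyl group on a flat five-membered ring; the Z-alkene of the triene must be made and kept; and the cyclohexa-1,3-diene A2 can undergo hydrogen shifts or aromatise at the temperature of its formation, which would erase C5' and C6'. The extra C3'=C4' alkene must then be reduced beside the conjugated C1'=C2' bond. Most seriously, opening A2 to an aryl ketone needs a C8 carbanion of the fully substituted coumarin or an acylation at its most hindered position in the presence of the prenyl group. The chosen route offers instead a union with the arene as aldehyde 30 under neutral conditions and stereocentres set by reactions of predictable sense.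

Alternative 2: The arene is cut at both C7–O and C8–C(=O), to a 7,8-aryne generated from silyl triflate A3 and the complete cyclohexene acid A4 (carbinol as 4-methoxybenzyl ether). Fluoride would release the aryne, the carboxylate of A4 would add through oxygen at C7, and the C8 anion would attack the ester carbonyl to give the o-hydroxyaryl ketone A5. For it: it is the most convergent plan, it forms the hindered aryl ketone and the free phenol in one step without redox changes, and the ring oxygen O1 favours the required regiochemistry of addition. On convergence it is stronger than the chosen route. Against it: the acyl shift must pass a four-membered transition state and competes with simple protonation of the aryl anion by A4, which would give the aryl ester. A3 needs its own multistep preparation on a lactone-bearing ring. A5 lacks the C6 prenyl group, which would have to be added afterwards beside an enone and an oxidatively labile ether. A4 still contains ring C and all three stereocentres, so the stereochemical work is only moved. The chosen route has the prenyl group in place before the union and relies on bond formations of lower risk.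

Alternative 3: Ring C is cut at C1'–C6', to the unsaturated epoxynitrile A6. Deprotonation at the γ-carbon would give a dienyl anion whose α-carbon opens the epoxide at C6' with inversion, closing the six-membered ring and releasing the C7' hydroxyl group; the alkene then moves into conjugation to give hydroxy nitrile A7. For it: C6' is set stereospecifically by SN2 opening, ring closure is an anionic alkylation that needs no catalyst and no selection among alkenes, and A7 is small and robust. In that respect it is stronger than the metathesis. Against it: A6 requires an enantiopure cis-dialkyl epoxide next to C5', for which neither catalyst nor substrate control is dependable; attack must occur at the epoxide carbon flanked by the branched C5'; and the base may add to the unsaturated nitrile. After ring closure the nitrile of A7 must still become an aryl ketone at C8, which again calls for a coumarin carbanion. The chosen route answers exactly this point with aldehyde 30 as electrophile, and it sets C6' and C7' together by an addition with a known anti preference.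

Key step: step 21

## Route

Step 1
Reactants: 1 hex-5-enoic acid; 2 (R)-4-benzyloxazolidin-2-one
Product: 4 (R)-4-benzyl-3-(hex-5-enoyl)oxazolidin-2-one, via hex-5-enoic pivalic anhydride 3 (not isolated)
Conditions: PivCl, Et3N, THF, −20 °C; then LiCl, 2, −20 °C → rt
Reagents that add atoms: none
Why: N-acylation of the oxazolidinone through a mixed anhydride; LiCl/Et3N activates the carbamate N–H so that no strong base is needed, and the hindered pivaloyl carbonyl of 3 is not attacked. No stereocentre is formed.

Step 2
Reactants: 4 (R)-4-benzyl-3-(hex-5-enoyl)oxazolidin-2-one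
Product: 6 (R)-4-benzyl-3-[(R)-2-methylhex-5-enoyl]oxazolidin-2-one, via sodium (Z)-enolate 5 (not isolated)
Conditions: NaN(SiMe3)2, THF, −78 °C; MeI, −78 → −40 °C
Reagents that add atoms: iodomethane, CI
Why: Evans asymmetric alkylation; the chelated (Z)-enolate 5 is shielded on one face by the benzyl group, so MeI enters from the other face and sets C5' as R. The minor diastereomer should be removable by chromatography or crystallisation.

Step 3
Reactants: 6 (R)-4-benzyl-3-[(R)-2-methylhex-5-enoyl]oxazolidin-2-one
Product: 8 (R)-2-methylhex-5-enoic acid, via lithium (R)-2-methylhex-5-eneperoxoate 7 (not isolated)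
Conditions: LiOH, H2O2, THF/H2O, 0 °C; Na2SO3; HCl to pH 2
Reagents that add atoms: hydrogen peroxide, OO (used as LiOOH)
Why: Hydroperoxide cleavage of the imide; the small, α-effect nucleophile attacks the exocyclic carbonyl and leaves the C5' centre untouched, and sulfite reduces peroxoate 7 to the acid. Auxiliary 2 is recovered.

Step 4
Reactants: 8 (R)-2-methylhex-5-enoic acid
Product: 10 (R)-N-methoxy-N,2-dimethylhex-5-enamide, via (R)-1-(1H-imidazol-1-yl)-2-methylhex-5-en-1-one 9 (not isolated)
Conditions: carbonyldiimidazole, CH2Cl2, rt; then MeNHOMe·HCl, rt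
Reagents that add atoms: N,O-dimethylhydroxylamine hydrochloride, CNOC.Cl
Why: Amide formation through acyl imidazole 9; the activation is mild and base-free, so the α-stereocentre should not epimerise.

Step 5
Reactants: 10 (R)-N-methoxy-N,2-dimethylhex-5-enamide
Product: 11 (R)-4-methyl-1-(trimethylsilyl)oct-7-en-1-yn-3-one
Conditions: Me3SiC≡CH, n-BuLi, THF, −78 °C; then 10, −78 → 0 °C; aq NH4Cl
Reagents that add atoms: ethynyltrimethylsilane, C#C[Si](C)(C)C
Why: Weinreb ketone synthesis; the chelated tetrahedral adduct persists until the quench, which prevents over-addition and keeps the α-centre from enolising. The two alkyne carbons become C1' and its methylene carbon.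

Step 6
Reactants: 11 (R)-4-methyl-1-(trimethylsilyl)oct-7-en-1-yn-3-one
Product: 12 (3S,4R)-4-methyl-1-(trimethylsilyl)oct-7-en-1-yn-3-ol
Conditions: Ru[(S,S)-TsDPEN](p-cymene) (2 mol%), i-PrOH, rt
Reagents that add atoms: none
Why: Noyori asymmetric transfer hydrogenation of an alkynyl ketone; the alkyne takes the place an aryl group has in aryl ketone reductions, so the (S,S)-catalyst should deliver hydride to give the (3S)-carbinol under catalyst control. The base-free amido complex avoids epimerisation at C5'.

Step 7
Reactants: 12 (3S,4R)-4-methyl-1-(trimethylsilyl)oct-7-en-1-yn-3-ol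
Product: 13 (3S,4R)-4-methyloct-7-en-1-yn-3-ol
Conditions: K2CO3 (cat.), MeOH, rt
Reagents that add atoms: none
Why: Methanolysis of the alkynyl C–Si bond; it frees the terminal alkyne needed for hydroiodination later and affects no stereocentre.

Step 8
Reactants: 13 (3S,4R)-4-methyloct-7-en-1-yn-3-ol
Product: 14 (3S,4R)-4-methyloct-7-en-1-yn-3-yl methanesulfonate
Conditions: MsCl, Et3N, CH2Cl2, −78 → 0 °C
Reagents that add atoms: methanesulfonyl chloride, CS(=O)(=O)Cl
Why: O-sulfonylation with retention at the carbinol carbon; the crude mesylate is used at once because secondary propargylic mesylates ionise on standing.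

Step 9
Reactants: 14 (3S,4R)-4-methyloct-7-en-1-yn-3-yl methanesulfonate; 15 acetaldehyde
Product: 17 (2S,3R,4R)-3-ethynyl-4-methyloct-7-en-2-ol, via ethyl[(M,4R)-4-methylocta-1,2,7-trien-1-yl]zinc 16 (not isolated)
Conditions: Pd(OAc)2 (5 mol%), PPh3 (5 mol%), Et2Zn (3 equiv), 15 (excess), THF, −78 → −20 °C; aq NH4Cl
Reagents that add atoms: none
Why: Palladium-catalysed, zinc-mediated propargylation (Marshall allenylzinc addition): zerovalent palladium displaces the mesylate anti in SN2' fashion, Et2Zn transmetalates to the (M)-allenylzinc 16, and 16 adds to 15 through a cyclic SE2' transition state. The new C6'–C7' bond forms on the face opposite the departed mesylate, which fixes C6' as R, and the aldehyde methyl group turns away from the allene substituent, which gives the anti adduct with C7' as S.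

Step 10
Reactants: 17 (2S,3R,4R)-3-ethynyl-4-methyloct-7-en-2-ol
Product: 18 tert-butyl{[(2S,3R,4R)-3-ethynyl-4-methyloct-7-en-2-yl]oxy}dimethylsilane
Conditions: t-BuMe2SiOTf, 2,6-lutidine, CH2Cl2, −78 → 0 °C
Reagents that add atoms: tert-butyldimethylsilyl trifluoromethanesulfonate, CC(C)(C)[Si](C)(C)OS(=O)(=O)C(F)(F)F
Why: Silylation of a hindered secondary alcohol with the silyl triflate; the ether shields the carbinol from the boron reagent of step 11 and from the oxidation of step 20.

Step 11
Reactants: 18 tert-butyl{[(2S,3R,4R)-3-ethynyl-4-methyloct-7-en-2-yl]oxy}dimethylsilane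
Product: 20 tert-butyl{[(2S,3S,4R)-3-(1-iodoethenyl)-4-methyloct-7-en-2-yl]oxy}dimethylsilane, via (Z)-2-iodoalkenyl-9-borabicyclononane 19 (not isolated)
Conditions: B-iodo-9-BBN, pentane, −20 → 0 °C; AcOH, 0 °C
Reagents that add atoms: B-iodo-9-borabicyclo[3.3.1]nonane, IB1C2CCCC1CCC2
Why: Haloboration followed by protodeboration; B–I adds syn to the terminal alkyne with boron on the terminal carbon and iodine on the internal one, and acetic acid cleaves the alkenyl C–B bond to give the 2-iodo-1-alkene. Terminal alkenes and silyl ethers should be inert to the reagent at this temperature; the descriptor at C6' changes to S only because the iodine-bearing carbon now ranks first.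

Step 12
Reactants: 21 phloroglucinol; 22 ethyl 2-methylacetoacetate
Product: 23 5,7-dihydroxy-3,4-dimethyl-2H-chromen-2-one
Conditions: H2SO4 (75%), rt
Reagents that add atoms: none
Why: Pechmann condensation; the keto carbon attacks the ring and the ester lactonises onto the neighbouring phenol. The threefold symmetry of 21 allows only one product.

Step 13
Reactants: 23 5,7-dihydroxy-3,4-dimethyl-2H-chromen-2-one
Product: 25 5,7-dihydroxy-3,4-dimethyl-2-oxo-2H-chromene-8-carbaldehyde, via 8-(N-methyl-N-phenyliminiomethyl)coumarin chloride 24 (not isolated)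
Conditions: PhN(Me)CHO, POCl3, ClCH2CH2Cl, rt → 70 °C; then aq NaOAc, 60 °C
Reagents that add atoms: N-methylformanilide, O=CN(C)c1ccccc1; water, O
Why: Vilsmeier–Haack formylation; in 5,7-dihydroxy-4-alkylcoumarins C8 (ortho to O7 and para to O5) is the position that iminium and acylium electrophiles are known to prefer over C6. The iminium group of 24 deactivates the ring against a second attack and is hydrolysed to the aldehyde.

Step 14
Reactants: 25 5,7-dihydroxy-3,4-dimethyl-2-oxo-2H-chromene-8-carbaldehyde
Product: 26 7-hydroxy-5-methoxy-3,4-dimethyl-2-oxo-2H-chromene-8-carbaldehyde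
Conditions: MeI (1.1 equiv), K2CO3 (1.1 equiv), acetone, rt → 40 °C
Reagents that add atoms: iodomethane, CI
Why: Williamson ether synthesis; the 7-OH is held in a hydrogen bond to the 8-formyl group and is the poorer nucleophile, so one equivalent of base and MeI should alkylate the free 5-OH, which is also para to the aldehyde and more acidic.

Step 15
Reactants: 26 7-hydroxy-5-methoxy-3,4-dimethyl-2-oxo-2H-chromene-8-carbaldehyde
Product: 27 5-methoxy-3,4-dimethyl-2-oxo-7-(prop-2-en-1-yloxy)-2H-chromene-8-carbaldehyde
Conditions: allyl bromide, K2CO3, DMF, 60 °C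
Reagents that add atoms: 3-bromoprop-1-ene, C=CCBr
Why: Williamson allylation of the remaining, chelated phenol; excess reagent and a polar solvent overcome its lower nucleophilicity, and O-alkylation is the only possible outcome on oxygen.

Step 16
Reactants: 27 5-methoxy-3,4-dimethyl-2-oxo-7-(prop-2-en-1-yloxy)-2H-chromene-8-carbaldehyde
Product: 28 7-hydroxy-5-methoxy-3,4-dimethyl-2-oxo-6-(prop-2-en-1-yl)-2H-chromene-8-carbaldehyde
Conditions: PhNEt2, 190 °C
Reagents that add atoms: none
Why: Aromatic Claisen rearrangement; the [3,3] shift from O7 can reach C6 or C8, but only the C6 adduct can tautomerise to a phenol because C8 carries the formyl group, so the reversible shift to C8 drains into the C6 product.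

Step 17
Reactants: 28 7-hydroxy-5-methoxy-3,4-dimethyl-2-oxo-6-(prop-2-en-1-yl)-2H-chromene-8-carbaldehyde
Product: 29 7-hydroxy-5-methoxy-3,4-dimethyl-6-(3-methylbut-2-en-1-yl)-2-oxo-2H-chromene-8-carbaldehyde
Conditions: 2-methylbut-2-ene (excess), second-generation Grubbs catalyst (H2IMes)(PCy3)Cl2Ru=CHPh (3 mol%), CH2Cl2, 40 °C
Reagents that add atoms: 2-methylbut-2-ene, CC=C(C)C
Why: Olefin cross-metathesis; the excess trisubstituted alkene caps the allyl terminus with an isopropylidene group and propene leaves. Phenol, aldehyde and the tetrasubstituted C3=C4 alkene are tolerated.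

Step 18
Reactants: 29 7-hydroxy-5-methoxy-3,4-dimethyl-6-(3-methylbut-2-en-1-yl)-2-oxo-2H-chromene-8-carbaldehyde
Product: 30 7-{[tert-butyl(dimethyl)silyl]oxy}-5-methoxy-3,4-dimethyl-6-(3-methylbut-2-en-1-yl)-2-oxo-2H-chromene-8-carbaldehyde
Conditions: t-BuMe2SiOTf, 2,6-lutidine, CH2Cl2, 0 °C
Reagents that add atoms: tert-butyldimethylsilyl trifluoromethanesulfonate, CC(C)(C)[Si](C)(C)OS(=O)(=O)C(F)(F)F
Why: Silylation of a chelated, doubly flanked phenol needs the silyl triflate; the aldehyde has no α-hydrogen and cannot form an enol ether. The ether removes the acidic proton for step 19 and the oxa-Michael donor for step 21.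

Step 19
Reactants: 20 tert-butyl{[(2S,3S,4R)-3-(1-iodoethenyl)-4-methyloct-7-en-2-yl]oxy}dimethylsilane; 30 7-{[tert-butyl(dimethyl)silyl]oxy}-5-methoxy-3,4-dimethyl-6-(3-methylbut-2-en-1-yl)-2-oxo-2H-chromene-8-carbaldehyde
Product: 32 7-{[tert-butyl(dimethyl)silyl]oxy}-8-{(3R,4R)-3-[(1S)-1-{[tert-butyl(dimethyl)silyl]oxy}ethyl]-1-hydroxy-4-methyl-2-methylideneoct-7-en-1-yl}-5-methoxy-3,4-dimethyl-6-(3-methylbut-2-en-1-yl)-2H-chromen-2-one (both epimers at the new carbinol carbon), via alkenylchromium dichloride 31 (not isolated)
Conditions: CrCl2 (6 equiv), NiCl2 (2 mol%), 20 (1.5 equiv), DMSO/THF, rt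
Reagents that add atoms: none
Why: Nozaki–Hiyama–Kishi coupling; zerovalent nickel inserts into the C–I bond and hands the alkenyl group to trivalent chromium, and alkenylchromium 31 adds only to the aldehyde, leaving lactone, silyl ethers and alkenes untouched. The new carbinol centre is formed without control, which does not matter because it is oxidised next.

Step 20
Reactants: 32 the allylic alcohol of step 19
Product: 33 7-{[tert-butyl(dimethyl)silyl]oxy}-8-{(3R,4R)-3-[(1S)-1-{[tert-butyl(dimethyl)silyl]oxy}ethyl]-4-methyl-2-methylideneoct-7-enoyl}-5-methoxy-3,4-dimethyl-6-(3-methylbut-2-en-1-yl)-2H-chromen-2-one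
Conditions: Dess–Martin periodinane, NaHCO3, CH2Cl2, 0 °C → rt
Reagents that add atoms: none
Why: Dess–Martin oxidation of a benzylic, allylic alcohol under buffered, neutral conditions; both epimers converge on one ketone, and the exo-methylene group should not migrate into conjugation with C6' without acid or base.

Step 21
Reactants: 33 the bis-silylated aryl 1,7-dienone of step 20
Product: 34 7-{[tert-butyl(dimethyl)silyl]oxy}-8-({(5R,6R)-6-[(1S)-1-{[tert-butyl(dimethyl)silyl]oxy}ethyl]-5-methylcyclohex-1-en-1-yl}carbonyl)-5-methoxy-3,4-dimethyl-6-(3-methylbut-2-en-1-yl)-2H-chromen-2-one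
Conditions: second-generation Grubbs catalyst (H2IMes)(PCy3)Cl2Ru=CHPh (10 mol%), 1,4-benzoquinone (20 mol%), toluene (0.005 M), 80 °C, argon sparge
Reagents that add atoms: none
Why: The ruthenium benzylidene first exchanges with the monosubstituted vinyl group at C2', the only unhindered and electron-neutral alkene; the new alkylidene then adds intramolecularly to the exo-methylene alkene at C1', and cycloreversion of the ruthenacyclobutane releases ring C and a ruthenium methylidene that carries the chain, with ethylene as the by-product. The closest known reaction type is ring-closing metathesis of α-methylene ketones and 2-substituted acrylates with a tethered terminal alkene to 1-acylcycloalkenes. Ring C is closed as a six-membered carbocycle from the 1,7-diene by formation of its endocyclic C1'=C2' bond, and the two branch points C5' and C6' in the tether favour the folded conformer. No stereocentre is formed, and C5', C6' and C7' lie off the reacting carbons and should not epimerise under neutral conditions. The step needs chemoselectivity among four alkenes: the prenyl alkene is trisubstituted and reacts far more slowly than the six-ring closure, and the C3=C4 alkene of ring B is tetrasubstituted and conjugated and is inert. High dilution works against dimerisation at the vinyl terminus, and sparging removes ethylene so that it cannot truncate the prenyl group. The silyl ether on O7 blocks oxa-Michael addition to the α-methylene ketone, and benzoquinone suppresses alkene migration by ruthenium hydrides.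

Step 22
Reactants: 34 the bis-silyl ether of step 21
Product: 35 7-hydroxy-8-({(5R,6R)-6-[(1S)-1-hydroxyethyl]-5-methylcyclohex-1-en-1-yl}carbonyl)-5-methoxy-3,4-dimethyl-6-(3-methylbut-2-en-1-yl)-2H-chromen-2-one
Conditions: Bu4NF, AcOH (1:1, 4 equiv each), THF, 0 → 40 °C
Reagents that add atoms: none
Why: Fluoride-induced desilylation of the aryl and the secondary silyl ether; the acetic acid buffer keeps the freed phenol protonated, so it should not add to C2' of the enone or open the lactone. No strong acid is used that could cyclise the prenyl group onto O7.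

## Compound list

1 | hex-5-enoic acid | OC(=O)CCCC=C | starting material
2 | (R)-4-benzyloxazolidin-2-one | O=C1N[C@H](Cc2ccccc2)CO1 | starting material
3 | hex-5-enoic pivalic anhydride | C=CCCCC(=O)OC(=O)C(C)(C)C | intermediate
4 | (R)-4-benzyl-3-(hex-5-enoyl)oxazolidin-2-one | C=CCCCC(=O)N1[C@H](Cc2ccccc2)COC1=O | intermediate
5 | sodium (Z)-enolate of 4 | C=CCC/C=C(\[O-])N1[C@H](Cc2ccccc2)COC1=O.[Na+] | intermediate
6 | (R)-4-benzyl-3-[(R)-2-methylhex-5-enoyl]oxazolidin-2-one | C=CCC[C@@H](C)C(=O)N1[C@H](Cc2ccccc2)COC1=O | intermediate
7 | lithium (R)-2-methylhex-5-eneperoxoate | C=CCC[C@@H](C)C(=O)O[O-].[Li+] | intermediate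
8 | (R)-2-methylhex-5-enoic acid | C=CCC[C@@H](C)C(O)=O | intermediate
9 | (R)-1-(1H-imidazol-1-yl)-2-methylhex-5-en-1-one | C=CCC[C@@H](C)C(=O)n1ccnc1 | intermediate
10 | (R)-N-methoxy-N,2-dimethylhex-5-enamide | C=CCC[C@@H](C)C(=O)N(C)OC | intermediate
11 | (R)-4-methyl-1-(trimethylsilyl)oct-7-en-1-yn-3-one | C=CCC[C@@H](C)C(=O)C#C[Si](C)(C)C | intermediate
12 | (3S,4R)-4-methyl-1-(trimethylsilyl)oct-7-en-1-yn-3-ol | C=CCC[C@@H](C)[C@H](O)C#C[Si](C)(C)C | intermediate
13 | (3S,4R)-4-methyloct-7-en-1-yn-3-ol | C=CCC[C@@H](C)[C@H](O)C#C | intermediate
14 | (3S,4R)-4-methyloct-7-en-1-yn-3-yl methanesulfonate | C=CCC[C@@H](C)[C@H](OS(C)(=O)=O)C#C | intermediate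
15 | acetaldehyde | CC=O | starting material
16 | ethyl[(M,4R)-4-methylocta-1,2,7-trien-1-yl]zinc (allene axis M) | CC[Zn]C=[C@]=C[C@H](C)CCC=C | intermediate
17 | (2S,3R,4R)-3-ethynyl-4-methyloct-7-en-2-ol | C#C[C@@H]([C@H](C)CCC=C)[C@H](C)O | intermediate
18 | tert-butyl{[(2S,3R,4R)-3-ethynyl-4-methyloct-7-en-2-yl]oxy}dimethylsilane | C#C[C@@H]([C@H](C)CCC=C)[C@H](C)O[Si](C)(C)C(C)(C)C | intermediate
19 | 9-[(1Z,3S,4R)-3-{(1S)-1-[tert-butyl(dimethyl)silyloxy]ethyl}-2-iodo-4-methylocta-1,7-dien-1-yl]-9-borabicyclo[3.3.1]nonane | I/C(=C\B1C2CCCC1CCC2)[C@@H]([C@H](C)CCC=C)[C@H](C)O[Si](C)(C)C(C)(C)C | intermediate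
20 | tert-butyl{[(2S,3S,4R)-3-(1-iodoethenyl)-4-methyloct-7-en-2-yl]oxy}dimethylsilane | C=C(I)[C@@H]([C@H](C)CCC=C)[C@H](C)O[Si](C)(C)C(C)(C)C | intermediate
21 | phloroglucinol (benzene-1,3,5-triol) | Oc1cc(O)cc(O)c1 | starting material
22 | ethyl 2-methylacetoacetate (ethyl 2-methyl-3-oxobutanoate) | CCOC(=O)C(C)C(C)=O | starting material
23 | 5,7-dihydroxy-3,4-dimethyl-2H-chromen-2-one | Cc1c(C)c2c(O)cc(O)cc2oc1=O | intermediate
24 | N-[(5,7-dihydroxy-3,4-dimethyl-2-oxo-2H-chromen-8-yl)methylidene]-N-methylanilinium chloride | Cc1c(C)c2c(O)cc(O)c(C=[N+](C)c3ccccc3)c2oc1=O.[Cl-] | intermediate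
25 | 5,7-dihydroxy-3,4-dimethyl-2-oxo-2H-chromene-8-carbaldehyde | Cc1c(C)c2c(O)cc(O)c(C=O)c2oc1=O | intermediate
26 | 7-hydroxy-5-methoxy-3,4-dimethyl-2-oxo-2H-chromene-8-carbaldehyde | COc1cc(O)c(C=O)c2oc(=O)c(C)c(C)c12 | intermediate
27 | 5-methoxy-3,4-dimethyl-2-oxo-7-(prop-2-en-1-yloxy)-2H-chromene-8-carbaldehyde | COc1cc(OCC=C)c(C=O)c2oc(=O)c(C)c(C)c12 | intermediate
28 | 7-hydroxy-5-methoxy-3,4-dimethyl-2-oxo-6-(prop-2-en-1-yl)-2H-chromene-8-carbaldehyde | COc1c(CC=C)c(O)c(C=O)c2oc(=O)c(C)c(C)c12 | intermediate
29 | 7-hydroxy-5-methoxy-3,4-dimethyl-6-(3-methylbut-2-en-1-yl)-2-oxo-2H-chromene-8-carbaldehyde | COc1c(CC=C(C)C)c(O)c(C=O)c2oc(=O)c(C)c(C)c12 | intermediate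
30 | 7-{[tert-butyl(dimethyl)silyl]oxy}-5-methoxy-3,4-dimethyl-6-(3-methylbut-2-en-1-yl)-2-oxo-2H-chromene-8-carbaldehyde | COc1c(CC=C(C)C)c(O[Si](C)(C)C(C)(C)C)c(C=O)c2oc(=O)c(C)c(C)c12 | intermediate
31 | dichloro{(3S,4R)-3-[(1S)-1-{[tert-butyl(dimethyl)silyl]oxy}ethyl]-4-methylocta-1,7-dien-2-yl}chromium | C=C([Cr](Cl)Cl)[C@@H]([C@H](C)CCC=C)[C@H](C)O[Si](C)(C)C(C)(C)C | intermediate
32 | 7-{[tert-butyl(dimethyl)silyl]oxy}-8-{(3R,4R)-3-[(1S)-1-{[tert-butyl(dimethyl)silyl]oxy}ethyl]-1-hydroxy-4-methyl-2-methylideneoct-7-en-1-yl}-5-methoxy-3,4-dimethyl-6-(3-methylbut-2-en-1-yl)-2H-chromen-2-one (both carbinol epimers) | COc1c(CC=C(C)C)c(O[Si](C)(C)C(C)(C)C)c(C(O)C(=C)[C@@H]([C@H](C)CCC=C)[C@H](C)O[Si](C)(C)C(C)(C)C)c2oc(=O)c(C)c(C)c12 | intermediate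
33 | 7-{[tert-butyl(dimethyl)silyl]oxy}-8-{(3R,4R)-3-[(1S)-1-{[tert-butyl(dimethyl)silyl]oxy}ethyl]-4-methyl-2-methylideneoct-7-enoyl}-5-methoxy-3,4-dimethyl-6-(3-methylbut-2-en-1-yl)-2H-chromen-2-one | COc1c(CC=C(C)C)c(O[Si](C)(C)C(C)(C)C)c(C(=O)C(=C)[C@@H]([C@H](C)CCC=C)[C@H](C)O[Si](C)(C)C(C)(C)C)c2oc(=O)c(C)c(C)c12 | intermediate
34 | 7-{[tert-butyl(dimethyl)silyl]oxy}-8-({(5R,6R)-6-[(1S)-1-{[tert-butyl(dimethyl)silyl]oxy}ethyl]-5-methylcyclohex-1-en-1-yl}carbonyl)-5-methoxy-3,4-dimethyl-6-(3-methylbut-2-en-1-yl)-2H-chromen-2-one | COc1c(CC=C(C)C)c(O[Si](C)(C)C(C)(C)C)c(C(=O)C2=CCC[C@@H](C)[C@H]2[C@H](C)O[Si](C)(C)C(C)(C)C)c2oc(=O)c(C)c(C)c12 | intermediate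
35 | 7-hydroxy-8-({(5R,6R)-6-[(1S)-1-hydroxyethyl]-5-methylcyclohex-1-en-1-yl}carbonyl)-5-methoxy-3,4-dimethyl-6-(3-methylbut-2-en-1-yl)-2H-chromen-2-one | COc1c(CC=C(C)C)c(O)c(C(=O)C2=CCC[C@@H](C)[C@H]2[C@H](C)O)c2oc(=O)c(C)c(C)c12 | target

## Step count and least certain steps

Total: 22 steps. Longest linear sequence: 15 steps (steps 1 to 11, then 19 to 22). The coumarin branch (steps 12 to 18) has 7 steps and joins at step 19.

Step 21 (key step). Ring closure at the crowded, electron-poor exo-methylene alkene may be slow. Dimerisation at the vinyl terminus, truncation of the prenyl group by ethylene, or ruthenium-hydride migration of the exo-methylene or vinyl double bond could then compete. Fallback: the metathesis is moved one step earlier, onto allylic alcohol 32, whose 1,1-disubstituted alkene is not electron-poor, is not a Michael acceptor and is activated by the free allylic hydroxyl group. With the same catalyst in CH2Cl2 at 40 °C, 32 should give the ring-closed carbinol F1, and oxidation of F1 with Dess–Martin periodinane/NaHCO3 returns to the route at 34.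

Step 9. The anti preference may erode because acetaldehyde is small and unbranched, and the branched allenylmetal may be lost by β-hydride elimination or protonation before it adds. Fallback for the selectivity: the C7' epimer mixture of 17 is oxidised with buffered Dess–Martin periodinane to the methyl ketone F2, which is reduced at once with catecholborane under (R)-Me-CBS oxazaborolidine control (toluene, −78 °C). C7' is then set by the catalyst, which distinguishes the methyl group from the branched C6' group, and the sequence comes back at 17. Catecholborane at low temperature leaves the alkene and alkyne alone, and the neutral oxidation limits epimerisation at C6'.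

Step 11. The Lewis-acidic boron iodide may attack the silyl ether, and traces of HI may add to the terminal alkene. Fallback: from 18, hydration of the terminal alkyne with (Ph3P)AuNTf2 (cat.) in wet dioxane gives the methyl ketone F3. Kinetic enolisation toward the methyl group with KN(SiMe3)2 at −78 °C and trapping with PhNTf2 gives the enol triflate F4. F4 undergoes the same CrCl2/NiCl2 coupling with 30 and returns to the route at 32.

Step 13. Substitution at C6 or twofold formylation may compete, because both positions are activated by two oxygen substituents. Fallback: C6 is occupied before the formyl group is introduced. From 23, the more acidic and less hindered 7-OH is masked with MOMCl/i-Pr2NEt to give the mono-MOM ether F5. The 5-OH is allylated (allyl bromide, K2CO3, DMF) to the allyl ether F6. Claisen rearrangement (PhNEt2, 190 °C) can deliver only to C6 and gives the 6-allyl phenol F7. Methylation (MeI, K2CO3, DMF) gives the methyl ether F8, and HCl in MeOH removes the MOM group to give the phenol F9. Ortho-formylation of F9 with MgCl2, Et3N and paraformaldehyde in MeCN can occur only at C8 and returns to the route at 28.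

Step 19. Addition to the doubly ortho-substituted aldehyde may be slow, so that the alkenylchromium is protonated or dimerises, and the silyl group on O7 may migrate to the new alkoxide. Fallback: from 20, iodine–lithium exchange with t-BuLi (2 equiv, Et2O, −78 °C) gives the alkenyllithium F10. Transmetalation with anhydrous CeCl3 gives the alkenylcerium dichloride F11, which should add to aldehyde 30 at −78 °C much faster than to the lactone and returns to the route at 32.

## Further compounds

F1 | step 21 | 7-{[tert-butyl(dimethyl)silyl]oxy}-8-[{(5R,6R)-6-[(1S)-1-{[tert-butyl(dimethyl)silyl]oxy}ethyl]-5-methylcyclohex-1-en-1-yl}(hydroxy)methyl]-5-methoxy-3,4-dimethyl-6-(3-methylbut-2-en-1-yl)-2H-chromen-2-one (both carbinol epimers) | COc1c(CC=C(C)C)c(O[Si](C)(C)C(C)(C)C)c(C(O)C2=CCC[C@@H](C)[C@H]2[C@H](C)O[Si](C)(C)C(C)(C)C)c2oc(=O)c(C)c(C)c12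
F2 | step 9 | (3R,4R)-3-ethynyl-4-methyloct-7-en-2-one | C#C[C@@H]([C@H](C)CCC=C)C(C)=O
F3 | step 11 | (3S,4R)-3-[(1S)-1-{[tert-butyl(dimethyl)silyl]oxy}ethyl]-4-methyloct-7-en-2-one | CC(=O)[C@@H]([C@H](C)CCC=C)[C@H](C)O[Si](C)(C)C(C)(C)C
F4 | step 11 | (3S,4R)-3-[(1S)-1-{[tert-butyl(dimethyl)silyl]oxy}ethyl]-4-methylocta-1,7-dien-2-yl trifluoromethanesulfonate | C=C(OS(=O)(=O)C(F)(F)F)[C@@H]([C@H](C)CCC=C)[C@H](C)O[Si](C)(C)C(C)(C)C
F5 | step 13 | 5-hydroxy-7-(methoxymethoxy)-3,4-dimethyl-2H-chromen-2-one | COCOc1cc(O)c2c(C)c(C)c(=O)oc2c1
F6 | step 13 | 7-(methoxymethoxy)-3,4-dimethyl-5-(prop-2-en-1-yloxy)-2H-chromen-2-one | COCOc1cc(OCC=C)c2c(C)c(C)c(=O)oc2c1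
F7 | step 13 | 5-hydroxy-7-(methoxymethoxy)-3,4-dimethyl-6-(prop-2-en-1-yl)-2H-chromen-2-one | COCOc1cc2oc(=O)c(C)c(C)c2c(O)c1CC=C
F8 | step 13 | 5-methoxy-7-(methoxymethoxy)-3,4-dimethyl-6-(prop-2-en-1-yl)-2H-chromen-2-one | COCOc1cc2oc(=O)c(C)c(C)c2c(OC)c1CC=C
F9 | step 13 | 7-hydroxy-5-methoxy-3,4-dimethyl-6-(prop-2-en-1-yl)-2H-chromen-2-one | COc1c(CC=C)c(O)cc2oc(=O)c(C)c(C)c12
F10 | step 19 | {(3R,4R)-3-[(1S)-1-{[tert-butyl(dimethyl)silyl]oxy}ethyl]-4-methylocta-1,7-dien-2-yl}lithium | [Li]C(=C)[C@@H]([C@H](C)CCC=C)[C@H](C)O[Si](C)(C)C(C)(C)C
F11 | step 19 | dichloro{(3S,4R)-3-[(1S)-1-{[tert-butyl(dimethyl)silyl]oxy}ethyl]-4-methylocta-1,7-dien-2-yl}cerium | Cl[Ce](Cl)C(=C)[C@@H]([C@H](C)CCC=C)[C@H](C)O[Si](C)(C)C(C)(C)C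
A1 | alternative 1 | (5S)-5-methyl-3-[(1Z,3E)-penta-1,3-dien-1-yl]furan-2(5H)-one | C/C=C/C=C\C1=C[C@H](C)OC1=O
A2 | alternative 1 | (3S,3aR,4R)-3,4-dimethyl-3a,4-dihydro-2-benzofuran-1(3H)-one | O=C1C2=CC=C[C@@H](C)[C@H]2[C@H](C)O1
A3 | alternative 2 | 5-methoxy-3,4-dimethyl-2-oxo-8-(trimethylsilyl)-2H-chromen-7-yl trifluoromethanesulfonate | COc1cc(OS(=O)(=O)C(F)(F)F)c([Si](C)(C)C)c2oc(=O)c(C)c(C)c12
A4 | alternative 2 | (5R,6R)-6-{(1S)-1-[(4-methoxyphenyl)methoxy]ethyl}-5-methylcyclohex-1-ene-1-carboxylic acid | OC(=O)C1=CCC[C@@H](C)[C@H]1[C@H](C)OCc1ccc(OC)cc1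
A5 | alternative 2 | 7-hydroxy-5-methoxy-8-[((5R,6R)-6-{(1S)-1-[(4-methoxyphenyl)methoxy]ethyl}-5-methylcyclohex-1-en-1-yl)carbonyl]-3,4-dimethyl-2H-chromen-2-one | COc1cc(O)c(C(=O)C2=CCC[C@@H](C)[C@H]2[C@H](C)OCc3ccc(OC)cc3)c2oc(=O)c(C)c(C)c12
A6 | alternative 3 | (2E,6R)-6-[(2R,3S)-3-methyloxiran-2-yl]hept-2-enenitrile | N#C/C=C/CC[C@@H](C)[C@H]1O[C@H]1C
A7 | alternative 3 | (5R,6R)-6-[(1S)-1-hydroxyethyl]-5-methylcyclohex-1-ene-1-carbonitrile | N#CC1=CCC[C@@H](C)[C@H]1[C@H](C)O
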